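**Assumption:** the (5aR,10bS) antipode of the aminoindanol N‑mesityl triazolium catalyst is taken to direct bond formation to the Re face of the enal β‑carbon; the sense is not established for this substrate pair, and the commercial antipode is used if it proves opposite.

**Retrosynthetic overview**
1. The dihydronaphthalene ring is closed last: acid ionises the p‑hydroxybenzylic C–O bond of an α‑veratrylidene γ‑lactol and the veratryl ring attacks the cation (Friedel–Crafts), setting the aryl group trans to the CH2O substituent.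
2. The lactol comes from DIBAL reduction of an (E)‑α‑veratrylidene γ‑lactone, itself made by aldol condensation of a γ‑lactone with veratraldehyde.
3. The γ‑lactone comes from an NHC homoenolate annulation: the β‑carbon of (E)‑4‑silyloxybut‑2‑enal, made nucleophilic by the carbene, attacks the aldehyde carbon of O‑pivaloylvanillin; this sets the one persistent stereocentre.
4. Ring order: a temporary γ‑lactone first (step 3); it is opened and replaced by the carbocycle in step 6. The lactone C5 centre is sacrificial, so only one centre needs catalyst control.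

**Step 1**
Reactants: 1 (tert‑butyldimethylsilyloxy)acetaldehyde; 2 (triphenylphosphoranylidene)acetaldehyde
Product: 3 (E)-4-[(tert-butyldimethylsilyl)oxy]but-2-enal
Conditions: 2 (1.05 equiv), PhMe, 80 °C
Reagents that add atoms: none
Why: Wittig olefination with the stabilised formyl ylide gives the (E)‑enal, and near‑stoichiometric ylide limits a second homologation.

**Step 2**
Reactants: 4 vanillin
Product: 5 4-formyl-2-methoxyphenyl pivalate
Conditions: PivCl, Et3N, DMAP (cat.), CH2Cl2, 0 °C → rt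
Reagents that add atoms: pivaloyl chloride, CC(C)(C)C(Cl)=O
Why: DMAP‑catalysed O‑acylation of the phenol gives an ester that makes the aldehyde more electrophilic for step 3, has no α‑hydrogens for step 4 and is cleaved by DIBAL in step 5.

**Step 3**
Reactants: 3 (E)-4-[(tert-butyldimethylsilyl)oxy]but-2-enal; 5 4-formyl-2-methoxyphenyl pivalate
Product: 7 (4R)-4-{[(tert-butyldimethylsilyl)oxy]methyl}-5-[3-methoxy-4-(pivaloyloxy)phenyl]dihydrofuran-2(3H)-one (C5 epimer mixture), via carbene-bound homoenolate 6 (not isolated)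
Conditions: (5aR,10bS)-2-mesityl-5a,10b-dihydro-4H,6H-indeno[2,1-b][1,2,4]triazolo[4,3-d][1,4]oxazin-2-ium chloride (10 mol%), DBU (10 mol%), Ti(Oi‑Pr)4 (20 mol%), CH2Cl2, 23 °C; 3 added slowly to 5 (1.5 equiv)
Reagents that add atoms: none
Why: Proposed new method: the carbene adds to 3 to give 6, whose β‑carbon attacks the Ti‑activated aldehyde of 5 on its Re face under catalyst face‑shielding (setting C4 as R), and the alkoxide then lactonises the acyl azolium and releases the catalyst; the closest known reaction type is the NHC homoenolate annulation of enals with aryl aldehydes to γ‑butyrolactones and its cooperative NHC/Ti(IV) enantioselective variant, extended here to a γ‑silyloxy enal in a cross‑coupling, and C5 forms as a cis/trans mixture that does not matter because C5 is ionised in step 6.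

**Step 4**
Reactants: 7 (4R)-4-{[(tert-butyldimethylsilyl)oxy]methyl}-5-[3-methoxy-4-(pivaloyloxy)phenyl]dihydrofuran-2(3H)-one; 8 veratraldehyde
Product: 11 (3E,4R)-3-(3,4-dimethoxybenzylidene)-4-{[(tert-butyldimethylsilyl)oxy]methyl}-5-[3-methoxy-4-(pivaloyloxy)phenyl]dihydrofuran-2(3H)-one, via aldol adduct 9 (not isolated), via mesylate 10 (not isolated)
Conditions: LiHMDS, THF, −78 °C; 8; MsCl, −78 → 0 °C; DBU, 0 °C → rt
Reagents that add atoms: methanesulfonyl chloride, CS(=O)(=O)Cl (its atoms stay only in 10 and leave again on elimination)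
Why: Aldol condensation (lithium lactone enolate addition, mesylation, E1cB elimination) gives the thermodynamically favoured (E)‑benzylidene lactone with the veratryl group cis to C4, the two new centres are transient, and C4 is untouched because it is not acidic under these conditions.

**Step 5**
Reactants: 11 (3E,4R)-3-(3,4-dimethoxybenzylidene)-4-{[(tert-butyldimethylsilyl)oxy]methyl}-5-[3-methoxy-4-(pivaloyloxy)phenyl]dihydrofuran-2(3H)-one
Product: 12 (3E,4R)-3-(3,4-dimethoxybenzylidene)-4-{[(tert-butyldimethylsilyl)oxy]methyl}-5-(4-hydroxy-3-methoxyphenyl)tetrahydrofuran-2-ol (anomer and C5 epimer mixture)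
Conditions: DIBAL‑H (4 equiv), CH2Cl2, −78 °C; Rochelle salt
Reagents that add atoms: none
Why: DIBAL partial reduction stops at the lactol because the tetrahedral aluminate is stable at −78 °C, and the excess hydride reductively cleaves the aryl pivalate to the free phenol; the new anomeric centre is uncontrolled and irrelevant.

**Step 6**
Reactants: 12 (3E,4R)-3-(3,4-dimethoxybenzylidene)-4-{[(tert-butyldimethylsilyl)oxy]methyl}-5-(4-hydroxy-3-methoxyphenyl)tetrahydrofuran-2-ol
Product: 15 (3R,4S)-4-(4-hydroxy-3-methoxyphenyl)-3-(hydroxymethyl)-6,7-dimethoxy-3,4-dihydronaphthalene-2-carbaldehyde (CNP0485134.1), via quinone methide 13 (not isolated), via silyl ether 14 (not isolated)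
Conditions: TFA, CH2Cl2, 0 °C; then H2O, rt
Reagents that add atoms: none
Why: Acid ionises the p‑hydroxybenzylic C–O bond of either C5 epimer to the same quinone methide (as its protonated benzylic cation), an intramolecular Friedel–Crafts alkylation by the veratryl ring para to its 3‑OMe closes the six‑membered ring with the aryl group entering anti to the pseudoaxial CH2OSi group (setting C4 as S, trans to C3), and aqueous TFA then removes the TBS ether.

**Compound list**
1 | (tert‑butyldimethylsilyloxy)acetaldehyde | O=CCO[Si](C)(C)C(C)(C)C | starting material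
2 | (triphenylphosphoranylidene)acetaldehyde | O=CC=P(c1ccccc1)(c1ccccc1)c1ccccc1 | starting material
3 | (E)-4-[(tert-butyldimethylsilyl)oxy]but-2-enal | O=C/C=C/CO[Si](C)(C)C(C)(C)C | intermediate
4 | vanillin (4-hydroxy-3-methoxybenzaldehyde) | COc1cc(C=O)ccc1O | starting material
5 | 4-formyl-2-methoxyphenyl pivalate | COc1cc(C=O)ccc1OC(=O)C(C)(C)C | intermediate
6 | carbene-bound homoenolate (extended Breslow intermediate of 3 on the triazolylidene) | Cc1cc(C)c(c(C)c1)N1C(=C(O)/C=C/CO[Si](C)(C)C(C)(C)C)N2[C@H]3c4ccccc4C[C@H]3OCC2=N1 | intermediate (not isolated)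
7 | (4R)-4-{[(tert-butyldimethylsilyl)oxy]methyl}-5-[3-methoxy-4-(pivaloyloxy)phenyl]dihydrofuran-2(3H)-one; C5 deliberately undefined (cis/trans mixture, cis expected major) | O=C1C[C@@H](C(c2ccc(OC(=O)C(C)(C)C)c(OC)c2)O1)CO[Si](C)(C)C(C)(C)C | intermediate
8 | veratraldehyde (3,4-dimethoxybenzaldehyde) | COc1ccc(C=O)cc1OC | starting material
9 | (4R)-3-[(3,4-dimethoxyphenyl)(hydroxy)methyl]-4-{[(tert-butyldimethylsilyl)oxy]methyl}-5-[3-methoxy-4-(pivaloyloxy)phenyl]dihydrofuran-2(3H)-one (formed as its lithium alkoxide; diastereomer mixture) | O=C1C(C(O)c2ccc(OC)c(OC)c2)[C@@H](C(c2ccc(OC(=O)C(C)(C)C)c(OC)c2)O1)CO[Si](C)(C)C(C)(C)C | intermediate (not isolated)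
10 | methanesulfonate of 9 | O=C1C(C(OS(C)(=O)=O)c2ccc(OC)c(OC)c2)[C@@H](C(c2ccc(OC(=O)C(C)(C)C)c(OC)c2)O1)CO[Si](C)(C)C(C)(C)C | intermediate (not isolated)
11 | (3E,4R)-3-(3,4-dimethoxybenzylidene)-4-{[(tert-butyldimethylsilyl)oxy]methyl}-5-[3-methoxy-4-(pivaloyloxy)phenyl]dihydrofuran-2(3H)-one (C5 epimers) | O=C1/C(=C/c2ccc(OC)c(OC)c2)[C@@H](C(c2ccc(OC(=O)C(C)(C)C)c(OC)c2)O1)CO[Si](C)(C)C(C)(C)C | intermediate
12 | (3E,4R)-3-(3,4-dimethoxybenzylidene)-4-{[(tert-butyldimethylsilyl)oxy]methyl}-5-(4-hydroxy-3-methoxyphenyl)tetrahydrofuran-2-ol (C2 and C5 epimers; in equilibrium with the open hydroxy‑enal) | OC1/C(=C/c2ccc(OC)c(OC)c2)[C@@H](C(c2ccc(O)c(OC)c2)O1)CO[Si](C)(C)C(C)(C)C | intermediate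
13 | (2E,3R)-2-(3,4-dimethoxybenzylidene)-3-{[(tert-butyldimethylsilyl)oxy]methyl}-4-(3-methoxy-4-oxocyclohexa-2,5-dien-1-ylidene)butanal (present as its O‑protonated benzylic cation under TFA) | O=C/C(=C/c1ccc(OC)c(OC)c1)[C@@H](C=C1C=CC(=O)C(OC)=C1)CO[Si](C)(C)C(C)(C)C | intermediate (not isolated)
14 | (3R,4S)-3-{[(tert-butyldimethylsilyl)oxy]methyl}-4-(4-hydroxy-3-methoxyphenyl)-6,7-dimethoxy-3,4-dihydronaphthalene-2-carbaldehyde | COc1cc([C@H]2c3cc(OC)c(OC)cc3C=C(C=O)[C@@H]2CO[Si](C)(C)C(C)(C)C)ccc1O | intermediate (not isolated)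
15 | (3R,4S)-4-(4-hydroxy-3-methoxyphenyl)-3-(hydroxymethyl)-6,7-dimethoxy-3,4-dihydronaphthalene-2-carbaldehyde | COc1cc([C@H]2c3cc(OC)c(OC)cc3C=C(C=O)[C@@H]2CO)ccc1O | target

**Totals:** 6 steps; longest linear sequence 5 (step 1 or 2, then steps 3–6).

**Steps most likely to fail**

Step 3 (key annulation). The risks are modest enantioselectivity, self‑annulation of the enal, loss of silanolate from the homoenolate, and an aryl aldehyde that is still too electron‑rich. The fallback sets out from 5 and comes back at 7, giving up the catalytic route for an auxiliary‑controlled aldol. (S)-4-Benzyloxazolidin-2-one is N‑acylated with methyl 4-chloro-4-oxobutanoate (n‑BuLi, THF, −78 °C) to give (S)-4-benzyl-3-(4-methoxy-4-oxobutanoyl)oxazolidin-2-one F1. Its Z‑boron enolate (Bu2BOTf, i‑Pr2NEt, CH2Cl2, −78 → 0 °C) adds to 5 in an Evans syn‑aldol to give methyl (3S,4S)-3-{[(4S)-4-benzyl-2-oxooxazolidin-3-yl]carbonyl}-4-hydroxy-4-[3-methoxy-4-(pivaloyloxy)phenyl]butanoate F2. This lactonises (cat. TsOH, CH2Cl2) to (4S)-4-benzyl-3-{[(2S,3S)-2-[3-methoxy-4-(pivaloyloxy)phenyl]-5-oxotetrahydrofuran-3-yl]carbonyl}oxazolidin-2-one F3. NaBH4 (THF–H2O, 0 °C) reduces the exocyclic imide carbonyl to give (4R,5S)-4-(hydroxymethyl)-5-[3-methoxy-4-(pivaloyloxy)phenyl]dihydrofuran-2(3H)-one F4. F4 is silylated at once (TBSCl, imidazole, DMF), before it can translactonise, to give 7 as its single (4R,5S) epimer, which the route carries forward unchanged.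

Step 5 (lactol reduction with pivalate cleavage). The risks are over‑reduction or incomplete ester cleavage. The fallback sets out from 11 and comes back at 15, reducing fully and oxidising late. Excess DIBAL‑H (6 equiv, CH2Cl2, −78 → 0 °C) gives (2E,3R)-2-(3,4-dimethoxybenzylidene)-3-{[(tert-butyldimethylsilyl)oxy]methyl}-4-(4-hydroxy-3-methoxyphenyl)butane-1,4-diol F5. TFA/CH2Cl2 then water cyclises and desilylates it to [(1S,2R)-1-(4-hydroxy-3-methoxyphenyl)-6,7-dimethoxy-1,2-dihydronaphthalene-2,3-diyl]dimethanol F6. MnO2 (CH2Cl2, rt) oxidises only the allylic primary alcohol to give 15.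

Step 6 (ionisation and ring closure). The risks are isomerisation of the lactol to a furan, some cis product, and acid‑induced oligomerisation of the enal. The fallback sets out from 11 and comes back at 15, closing the ring at the lactone oxidation level. TfOH (cat., CH2Cl2, 0 °C) ionises the benzylic lactone C–O bond (known type: arene alkylation by γ‑aryl‑γ‑butyrolactones; stronger acid is needed because the acyloxy‑aryl group stabilises the cation less). Ring closure gives (3R,4S)-3-{[(tert-butyldimethylsilyl)oxy]methyl}-6,7-dimethoxy-4-[3-methoxy-4-(pivaloyloxy)phenyl]-3,4-dihydronaphthalene-2-carboxylic acid F7. Aqueous acid in the same pot removes the silyl group and the hydroxy acid closes to (3aR,4S)-6,7-dimethoxy-4-[3-methoxy-4-(pivaloyloxy)phenyl]-3a,4-dihydronaphtho[2,3-c]furan-1(3H)-one F8. DIBAL‑H (4 equiv, CH2Cl2, −78 °C) reduces the lactone and cleaves the pivalate to give (3aR,4S)-4-(4-hydroxy-3-methoxyphenyl)-6,7-dimethoxy-1,3,3a,4-tetrahydronaphtho[2,3-c]furan-1-ol F9, the ring‑closed tautomer of 15, which opens to it.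

**Further compounds**
F1 | step 3 | (S)-4-benzyl-3-(4-methoxy-4-oxobutanoyl)oxazolidin-2-one | COC(=O)CCC(=O)N1[C@@H](Cc2ccccc2)COC1=O
F2 | step 3 | methyl (3S,4S)-3-{[(4S)-4-benzyl-2-oxooxazolidin-3-yl]carbonyl}-4-hydroxy-4-[3-methoxy-4-(pivaloyloxy)phenyl]butanoate | COC(=O)C[C@@H]([C@H](O)c1ccc(OC(=O)C(C)(C)C)c(OC)c1)C(=O)N1[C@@H](Cc2ccccc2)COC1=O
F3 | step 3 | (4S)-4-benzyl-3-{[(2S,3S)-2-[3-methoxy-4-(pivaloyloxy)phenyl]-5-oxotetrahydrofuran-3-yl]carbonyl}oxazolidin-2-one | O=C1C[C@@H]([C@@H](c2ccc(OC(=O)C(C)(C)C)c(OC)c2)O1)C(=O)N1[C@@H](Cc2ccccc2)COC1=O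
F4 | step 3 | (4R,5S)-4-(hydroxymethyl)-5-[3-methoxy-4-(pivaloyloxy)phenyl]dihydrofuran-2(3H)-one | O=C1C[C@@H]([C@@H](c2ccc(OC(=O)C(C)(C)C)c(OC)c2)O1)CO
F5 | step 5 | (2E,3R)-2-(3,4-dimethoxybenzylidene)-3-{[(tert-butyldimethylsilyl)oxy]methyl}-4-(4-hydroxy-3-methoxyphenyl)butane-1,4-diol (C4 epimers) | OC/C(=C/c1ccc(OC)c(OC)c1)[C@@H](C(O)c1ccc(O)c(OC)c1)CO[Si](C)(C)C(C)(C)C
F6 | step 5 | [(1S,2R)-1-(4-hydroxy-3-methoxyphenyl)-6,7-dimethoxy-1,2-dihydronaphthalene-2,3-diyl]dimethanol | COc1cc([C@H]2c3cc(OC)c(OC)cc3C=C(CO)[C@@H]2CO)ccc1O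
F7 | step 6 | (3R,4S)-3-{[(tert-butyldimethylsilyl)oxy]methyl}-6,7-dimethoxy-4-[3-methoxy-4-(pivaloyloxy)phenyl]-3,4-dihydronaphthalene-2-carboxylic acid | COc1cc([C@H]2c3cc(OC)c(OC)cc3C=C(C(=O)O)[C@@H]2CO[Si](C)(C)C(C)(C)C)ccc1OC(=O)C(C)(C)C
F8 | step 6 | (3aR,4S)-6,7-dimethoxy-4-[3-methoxy-4-(pivaloyloxy)phenyl]-3a,4-dihydronaphtho[2,3-c]furan-1(3H)-one | COc1cc([C@H]2c3cc(OC)c(OC)cc3C=C3C(=O)OC[C@H]23)ccc1OC(=O)C(C)(C)C
F9 | step 6 | (3aR,4S)-4-(4-hydroxy-3-methoxyphenyl)-6,7-dimethoxy-1,3,3a,4-tetrahydronaphtho[2,3-c]furan-1-ol (C1 epimers) | COc1cc([C@H]2c3cc(OC)c(OC)cc3C=C3C(O)OC[C@H]23)ccc1O
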